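**Retrosynthetic overview** (pyrone atoms O1–C6; side chain C7 on the ring to C19)
1. Last bond made: C10–C11, by a nickel-catalysed enantioconvergent radical cross-electrophile coupling of alkenyl bromide 10 (pyrone–C7=C8–C9=C10–Br) with racemic allylic chloride 19 (C11–C19). This step also sets C11.
2. Chloride 19 comes from two successive aldol condensations on pentan-3-one (C13–C15 and their methyls): first with (S)-2-methylbutanal (C16–C19, the C17 centre from the chiral pool), then with racemic 2-chloropropanal (C11, C12).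
3. Bromide 10 comes from an aldol condensation of a second pentan-3-one with (E)-3-bromo-2-methylacrolein (C8–C10). The only ring, the 4-hydroxy-2-pyrone, is then closed on that ketone with methylmalonyl dichloride (C2–C4) before the coupling.

Assumption: racemic 2-chloropropanal and methylmalonyl dichloride are taken as catalogue chemicals, and the (3aR,8aS) ligand antipode named in step 7 is assumed to give the (S) centre at C11 (its mirror image is used if a pilot run shows the opposite sense).

**Route**

Step 1
Reactants: 1 methacrolein (2-methylprop-2-enal)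
Product: 3 (E)-3-bromo-2-methylprop-2-enal, via dibromo aldehyde 2 (not isolated)
Conditions: Br2, CH2Cl2, −20 °C; then Et3N, 0 °C → rt; distillation
Reagents that add atoms: bromine, BrBr
Why: Bromination–dehydrobromination: Br2 adds across the enal C=C and Et3N removes HBr (the α-bromine with a CH2Br hydrogen) to give the conjugated β-bromo enal, whose E isomer (Br anti to CHO) is the thermodynamically favoured one.

Step 2
Reactants: 3 (E)-3-bromo-2-methylprop-2-enal; 4 pentan-3-one
Product: 7 (4E,6E)-7-bromo-4,6-dimethylhepta-4,6-dien-3-one, via lithium aldolate 5 (not isolated), via aldol mesylate 6 (not isolated)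
Conditions: LiN(SiMe3)2, THF, −78 °C; 3; then MsCl, Et3N, −78 → 0 °C → rt
Reagents that add atoms: none
Why: Directed aldol condensation: the lithium enolate of the symmetrical ketone adds 1,2 to the enal, and mesylation of the aldolate followed by E1cB elimination gives the (E)-trisubstituted enone (acyl trans to the alkenyl group) while the vinyl bromide geometry is untouched.

Step 3
Reactants: 7 (4E,6E)-7-bromo-4,6-dimethylhepta-4,6-dien-3-one; 8 methylmalonyl dichloride
Product: 10 6-[(2E,4E)-5-bromo-4-methylpenta-2,4-dien-2-yl]-4-hydroxy-3,5-dimethyl-2H-pyran-2-one, via silyl enol ether 9 (not isolated)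
Conditions: TMSOTf (1.05 equiv), Et3N (1.05 equiv), Et2O, 0 °C; then 8, −78 °C → rt
Reagents that add atoms: none
Why: Pyrone annulation of a silyl enol ether with a malonyl dichloride: soft enolisation can only occur at the ethyl CH2, C-acylation of 9 by 8 (or the chlorocarbonyl ketene derived from it) gives a β-diketo acid chloride whose enol oxygen closes the lactone, and tautomerisation gives the 4-hydroxy-2-pyrone with the vinyl bromide and both E alkenes unchanged.

Step 4
Reactants: 11 (S)-2-methylbutan-1-ol
Product: 12 (S)-2-methylbutanal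
Conditions: TEMPO (1 mol %), KBr (10 mol %), NaOCl, NaHCO3, CH2Cl2/H2O, 0 °C; distilled and used the same day
Reagents that add atoms: none
Why: Anelli-type oxoammonium oxidation in a buffered two-phase system is fast at 0 °C and does not enolise the aldehyde, so the (S) centre taken from the chiral pool is kept.

Step 5
Reactants: 4 pentan-3-one; 12 (S)-2-methylbutanal
Product: 15 (4E,6S)-4,6-dimethyloct-4-en-3-one, via lithium aldolate 13 (not isolated), via aldol mesylate 14 (not isolated)
Conditions: LiN(SiMe3)2, THF, −78 °C; 12; then MsCl, Et3N, −78 → 0 °C; DBU, 0 °C → rt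
Reagents that add atoms: none
Why: Directed aldol condensation as in step 2: addition at −78 °C is faster than enolisation of the α-branched aldehyde so the (S) centre is kept, and E1cB elimination of the mesylate gives the (E)-enone.

Step 6
Reactants: 15 (4E,6S)-4,6-dimethyloct-4-en-3-one; 16 2-chloropropanal (racemic)
Product: 19 (3E,6E,8S)-2-chloro-4,6,8-trimethyldeca-3,6-dien-5-one (1:1 at C2), via lithium aldolate 17 (not isolated), via aldol mesylate 18 (not isolated)
Conditions: LiN(SiMe3)2, THF, −78 °C; 16; then MsCl, Et3N, −78 → 0 °C → rt; used promptly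
Reagents that add atoms: none
Why: Directed aldol condensation: LiN(SiMe3)2 deprotonates 15 kinetically at the α' CH2 (not at the γ C–H), the cross-conjugated enolate adds to the α-chloro aldehyde at −78 °C, and mesylation then E1cB elimination with Et3N gives the (E) γ-chloro enone, whose chlorine-bearing centre is left racemic on purpose because the next step is stereoconvergent.

Step 7
Reactants: 10 6-[(2E,4E)-5-bromo-4-methylpenta-2,4-dien-2-yl]-4-hydroxy-3,5-dimethyl-2H-pyran-2-one; 19 (3E,6E,8S)-2-chloro-4,6,8-trimethyldeca-3,6-dien-5-one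
Product: 22 4-hydroxy-3,5-dimethyl-6-[(2E,4E,6S,7E,10E,12S)-4,6,8,10,12-pentamethyl-9-oxotetradeca-2,4,7,10-tetraen-2-yl]-2H-pyran-2-one, via silyl ether 20 (not isolated), via silylated coupling product 21 (not isolated)
Conditions: BSA (1.1 equiv), DMA, rt; then 19 (1.3 equiv), NiCl2(dme) (nickel dichloride–1,2-dimethoxyethane complex, 10 mol %), (3aR,3a'R,8aS,8a'S)-2,2'-(cyclopropane-1,1-diyl)bis(3a,8a-dihydro-8H-indeno[1,2-d]oxazole) (11 mol %), manganese powder (3 equiv), NaI (0.5 equiv), 0 °C; aq. citric acid work-up
Reagents that add atoms: none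
Why: Proposed new method: zerovalent nickel carrying the chiral bis(oxazoline) inserts into the C–Br bond of 20 with retention of the E geometry, monovalent nickel (helped by the allylic iodide formed with NaI) abstracts the halogen from either epimer of 19 to give one planar enone-stabilised allyl radical, this radical is captured at its less hindered secondary terminus by the chiral alkenylnickel to give a trivalent nickel species that reductively eliminates the C10–C11 bond with the ligand choosing the face, so both epimers converge on the (S) centre at C11 while the remote (S) sec-butyl centre is a spectator, manganese turns the catalyst over, the transient silyl ether keeps the acidic pyrone OH from protonating alkenylnickel or being O-allylated and falls off in the acidic work-up; the closest known reaction type is the nickel-catalysed enantioconvergent reductive cross-coupling of alkenyl bromides with racemic secondary benzylic chlorides, extended here to a vinylogous α-chloro ketone.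

**Compound list**

1 | methacrolein (2-methylprop-2-enal) | CC(=C)C=O | starting material
2 | 2,3-dibromo-2-methylpropanal (racemic) | CC(Br)(CBr)C=O | intermediate
3 | (E)-3-bromo-2-methylprop-2-enal | O=C/C(C)=C/Br | intermediate
4 | pentan-3-one | CCC(=O)CC | starting material
5 | lithium (6E)-7-bromo-4,6-dimethyl-3-oxohept-6-en-5-olate (diastereomer mixture) | CCC(=O)C(C)C([O-])/C(C)=C/Br.[Li+] | intermediate
6 | (6E)-7-bromo-4,6-dimethyl-3-oxohept-6-en-5-yl methanesulfonate (diastereomer mixture) | CCC(=O)C(C)C(OS(C)(=O)=O)/C(C)=C/Br | intermediate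
7 | (4E,6E)-7-bromo-4,6-dimethylhepta-4,6-dien-3-one | CCC(=O)/C(C)=C/C(C)=C/Br | intermediate
8 | methylmalonyl dichloride (2-methylpropanedioyl dichloride) | CC(C(=O)Cl)C(=O)Cl | starting material
9 | (2Z,4E,6E)-7-bromo-4,6-dimethyl-3-(trimethylsilyloxy)hepta-2,4,6-triene | C/C=C(\O[Si](C)(C)C)/C(C)=C/C(C)=C/Br | intermediate
10 | 6-[(2E,4E)-5-bromo-4-methylpenta-2,4-dien-2-yl]-4-hydroxy-3,5-dimethyl-2H-pyran-2-one | Br/C=C(C)/C=C(\C)c1oc(=O)c(C)c(O)c1C | intermediate
11 | (S)-2-methylbutan-1-ol | CC[C@H](C)CO | starting material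
12 | (S)-2-methylbutanal | CC[C@H](C)C=O | intermediate
13 | lithium (6S)-4,6-dimethyl-3-oxooctan-5-olate (mixture at C4 and C5) | CCC(=O)C(C)C([O-])[C@@H](C)CC.[Li+] | intermediate
14 | (6S)-4,6-dimethyl-3-oxooctan-5-yl methanesulfonate (mixture at C4 and C5) | CCC(=O)C(C)C(OS(C)(=O)=O)[C@@H](C)CC | intermediate
15 | (4E,6S)-4,6-dimethyloct-4-en-3-one | CCC(=O)/C(C)=C/[C@@H](C)CC | intermediate
16 | 2-chloropropanal (racemic) | CC(Cl)C=O | starting material
17 | lithium (6E,8S)-2-chloro-4,6,8-trimethyl-5-oxodec-6-en-3-olate (mixture at C2, C3, C4) | CC(Cl)C([O-])C(C)C(=O)/C(C)=C/[C@@H](C)CC.[Li+] | intermediate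
18 | (6E,8S)-2-chloro-4,6,8-trimethyl-5-oxodec-6-en-3-yl methanesulfonate (mixture at C2, C3, C4) | CC(Cl)C(OS(C)(=O)=O)C(C)C(=O)/C(C)=C/[C@@H](C)CC | intermediate
19 | (3E,6E,8S)-2-chloro-4,6,8-trimethyldeca-3,6-dien-5-one (1:1 at C2) | CC(Cl)/C=C(\C)C(=O)/C(C)=C/[C@@H](C)CC | intermediate
20 | 6-[(2E,4E)-5-bromo-4-methylpenta-2,4-dien-2-yl]-3,5-dimethyl-4-(trimethylsilyloxy)-2H-pyran-2-one | Br/C=C(C)/C=C(\C)c1oc(=O)c(C)c(O[Si](C)(C)C)c1C | intermediate
21 | 3,5-dimethyl-6-[(2E,4E,6S,7E,10E,12S)-4,6,8,10,12-pentamethyl-9-oxotetradeca-2,4,7,10-tetraen-2-yl]-4-(trimethylsilyloxy)-2H-pyran-2-one | CC[C@H](C)/C=C(\C)C(=O)/C(C)=C/[C@@H](C)/C=C(C)/C=C(\C)c1oc(=O)c(C)c(O[Si](C)(C)C)c1C | intermediate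
22 | 4-hydroxy-3,5-dimethyl-6-[(2E,4E,6S,7E,10E,12S)-4,6,8,10,12-pentamethyl-9-oxotetradeca-2,4,7,10-tetraen-2-yl]-2H-pyran-2-one | CC[C@H](C)/C=C(\C)C(=O)/C(C)=C/[C@@H](C)/C=C(C)/C=C(\C)c1oc(=O)c(C)c(O)c1C | target

**Totals**
Total step count: 7. Longest linear sequence: 4 steps (1 → 2 → 3 → 7, or 4 → 5 → 6 → 7).

**Three steps most likely to fail**

Step 7 (key coupling). The risks are homocoupling or reduction of the very reactive allylic chloride at zerovalent nickel, and an unproven level of enantiocontrol for a non-benzylic radical. The fallback changes how the radical is made. It sets out from 15 and comes back at 22. Enone 15 is taken through the protocol of step 6 with acrolein in place of 16, giving the lithium aldolate F1, its mesylate F2 and, after elimination, (3E,6E,8S)-4,6,8-trimethyldeca-1,3,6-trien-5-one F3. F3 and silyl ether 20 (made from 10 with BSA as in step 7) are then joined in a dual hydrogen-atom-transfer/nickel hydroalkenylation (Fe(acac)3, PhSiH3, NiBr2(diglyme), the same chiral bis(oxazoline), manganese powder, DMA). An iron hydride transfers a hydrogen atom to the terminal CH2 of F3, which gives the same C11 allyl radical slowly and without any allylic halide, and the chiral alkenylnickel derived from 20 captures it to give 21 and, after the acidic work-up, 22.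

Step 3 (pyrone annulation on the bromodienone). The risks are competing vinylogous enolisation and a poor acylation/cyclisation yield in the presence of the ammonium triflate. The fallback builds the ring first and the diene second. It sets out from 4 and 8 and comes back at 10. Pentan-3-one 4 is silylated (TMSOTf, Et3N) to (Z)-3-(trimethylsilyloxy)pent-2-ene F4, which is annulated with 8 to 6-ethyl-4-hydroxy-3,5-dimethyl-2H-pyran-2-one F5. The dianion of F5 (LiN(iPr)2, 2.2 equiv, THF, −78 °C; deprotonation at OH and at the ethyl CH2) adds to bromo enal 3 to give 6-[(4E)-5-bromo-3-hydroxy-4-methylpent-4-en-2-yl]-4-hydroxy-3,5-dimethyl-2H-pyran-2-one F6. Acid-catalysed dehydration (TsOH, toluene, 60 °C) into conjugation with the pyrone gives 10.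

Step 6 (α-chloro aldehyde aldol condensation). The risks are closure of the chlorohydrin aldolate to an epoxide and loss or displacement of the allylic chloride during the elimination. The fallback carries the C11 oxygen through the condensation and installs chlorine last. It sets out from 15 and comes back at 19. Enone 15 is condensed by the step 6 protocol with racemic 2-(tert-butyldimethylsilyloxy)propanal, giving the lithium aldolate F7, its mesylate F8 and (3E,6E,8S)-2-(tert-butyldimethylsilyloxy)-4,6,8-trimethyldeca-3,6-dien-5-one F9. HF·pyridine in THF frees the allylic alcohol (3E,6E,8S)-2-hydroxy-4,6,8-trimethyldeca-3,6-dien-5-one F10. PPh3 and N-chlorosuccinimide (CH2Cl2, 0 °C) convert F10 into 19; the conjugated secondary chloride is favoured over the transposed tertiary one.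

**Further compounds**

F1 | step 7 | lithium (6E,8S)-4,6,8-trimethyl-5-oxodeca-1,6-dien-3-olate (mixture at C3 and C4) | C=CC([O-])C(C)C(=O)/C(C)=C/[C@@H](C)CC.[Li+]
F2 | step 7 | (6E,8S)-4,6,8-trimethyl-5-oxodeca-1,6-dien-3-yl methanesulfonate (mixture at C3 and C4) | C=CC(OS(C)(=O)=O)C(C)C(=O)/C(C)=C/[C@@H](C)CC
F3 | step 7 | (3E,6E,8S)-4,6,8-trimethyldeca-1,3,6-trien-5-one | C=C/C=C(\C)C(=O)/C(C)=C/[C@@H](C)CC
F4 | step 3 | (Z)-3-(trimethylsilyloxy)pent-2-ene | C/C=C(\O[Si](C)(C)C)CC
F5 | step 3 | 6-ethyl-4-hydroxy-3,5-dimethyl-2H-pyran-2-one | CCc1oc(=O)c(C)c(O)c1C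
F6 | step 3 | 6-[(4E)-5-bromo-3-hydroxy-4-methylpent-4-en-2-yl]-4-hydroxy-3,5-dimethyl-2H-pyran-2-one (diastereomer mixture) | CC(C(O)/C(C)=C/Br)c1oc(=O)c(C)c(O)c1C
F7 | step 6 | lithium (6E,8S)-2-(tert-butyldimethylsilyloxy)-4,6,8-trimethyl-5-oxodec-6-en-3-olate (mixture at C2, C3, C4) | CC(O[Si](C)(C)C(C)(C)C)C([O-])C(C)C(=O)/C(C)=C/[C@@H](C)CC.[Li+]
F8 | step 6 | (6E,8S)-2-(tert-butyldimethylsilyloxy)-4,6,8-trimethyl-5-oxodec-6-en-3-yl methanesulfonate (mixture at C2, C3, C4) | CC(O[Si](C)(C)C(C)(C)C)C(OS(C)(=O)=O)C(C)C(=O)/C(C)=C/[C@@H](C)CC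
F9 | step 6 | (3E,6E,8S)-2-(tert-butyldimethylsilyloxy)-4,6,8-trimethyldeca-3,6-dien-5-one (1:1 at C2) | CC(O[Si](C)(C)C(C)(C)C)/C=C(\C)C(=O)/C(C)=C/[C@@H](C)CC
F10 | step 6 | (3E,6E,8S)-2-hydroxy-4,6,8-trimethyldeca-3,6-dien-5-one (1:1 at C2) | CC(O)/C=C(\C)C(=O)/C(C)=C/[C@@H](C)CC
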